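The noon run stands at the flask's concentration, and the meeting began from it.

| flask | starting material | second substrate | free catalyst | remark | time |
|---|---|---|---|---|---|
| winter | 0.48 M | 0.50 equiv | 1.8 mol% | run made earlier |  |
| midnight | 1.9 M | 0.50 equiv | 1.8 mol% | run made earlier |  |
| noon | 0.96 M | 0.75 equiv | 1.8 mol% | run made earlier |  |
| flask | 0.96 M | 0.500 equiv | 1.8 mol% |  | 40 min |

| run | time / min | target / % | isomer of the product / % |
|---|---|---|---|
| winter | 3.00 | 5 | 4 |
| winter | 6.00 | 10 | 1 |
| winter | 12.0 | 17 | 4 |
| winter | 20.0 | 17 | 6 |
| winter | 40.0 | 27 | 10 |
| midnight | 8.00 | 14 | 4 |
| midnight | 15.0 | 24 | 0 |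
| midnight | 25.0 | 28 | 8 |
| midnight | 30.0 | 30 | 11 |
| midnight | 40.0 | 33 | 13 |
| noon | 3.00 | 2 | 0 |
| noon | 6.00 | 10 | 4 |
| noon | 12.0 | 19 | 4 |
| noon | 20.0 | 27 | 6 |
| noon | 40.0 | 32 | 11 |

(readings scatter by 2 percentage points)

- percent here means starting material units held: one self-condensation product counts as two
- the analysis behind the earlier runs scatters by 2 percentage points, standard deviation

- how much target the flask holds at 40 min, in percent of the starting material charged
- how much isomer of the product the flask holds at 40 min, in percent of the starting material charged
- how much self-condensation product the flask holds at 40 min, in percent of the starting material charged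
- how much starting material the flask holds at 40 min, in percent of the starting material charged

Minutes. Present were a kineticist, an analyst and the chair. The chair asked where one molecule of starting material goes. The kineticist answered that it meets a fork: through the catalyst to target and isomer, or into self-condensation product, of which there are no readings. She proposed that the catalytic exit runs in proportion to c(starting material), so that the slope of target plus isomer reports what is left.

The analyst read the noon run. That sum climbs by 0.0192 min⁻¹ of the charge up to 12.0 min, then by 0.00500 min⁻¹ between 20.0 min and 40.0 min. The ratio is 0.261, a rough reading, since each value scatters by 2 percentage points.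

The kineticist treated the early slope as the rate at the full charge, took this ratio as the fraction left at mid-window and, assuming an exponential fall, reckoned 16.7% left at 40 min. The chair assumed that the smaller second-substrate charge changes little and took noon's 43.0% of target plus isomer. This gave the fork share, a selectivity: the part of the consumed starting material found as target plus isomer, 51.6%. The balance gave a reckoned 40.3% of self-condensation product.

The forecast gives target 30%, isomer 11%, self-condensation product 8% and starting material 51%, so it differs from the meeting's reckoning on the last two, and it notes: "Self-condensation product was never measured."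

The flask gives target 34.0%, isomer 11.5%, self-condensation product 41.2% and starting material 13.2%.

    2 catalyst intermediate A ⇌ resting dimer, settled at all times (K = 62.0 M⁻¹)
    starting material + free catalyst ⇌ catalyst intermediate A (K = 93.0 M⁻¹, k = 2.37 M⁻¹ min⁻¹)
    catalyst intermediate A → free catalyst + target (k = 3.96 min⁻¹)
    target ⇌ isomer of the product (K = 0.499, k = 0.0238 min⁻¹)
    2 starting material → self-condensation product (k = 0.0255 M⁻¹ min⁻¹)
    second substrate + free catalyst ⇌ catalyst intermediate B (K = 4.04 M⁻¹, k = 0.851 M⁻¹ min⁻¹)
    catalyst intermediate B → free catalyst + second product (k = 25.3 min⁻¹)

The flask's fork share comes to 52.4%. Applied to the neighbour charged at 0.58 M, which has consumed 75.7%, the reckoned share gives 39.0% of target plus isomer, and that neighbour holds 39.9%. The flask has not come to rest: 13% of its starting material remains. Ten times the time takes that to 0%, and nearly all of it appears as target plus isomer. Self-condensation product gains 1 point, while target reaches 38.6% and isomer 19.2%.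

Readings and results stem from a simulated flask on assumed constants, noise included.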